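Early on, target accounts for nearly all of the substrate lost: at 10.0 min, Wednesday's run has lost 14 percentage points of substrate and holds 14.0 % of target.

| setting | Wednesday's | Saturday's | flask |
|---|---|---|---|
| substrate | 0.067 M | 0.15 M | 0.10 M |
| gas phase | 18 mM (held) | 18 mM (held) | 18 mM (held) |
| remark | run made earlier | run made earlier |  |
| time |  |  | 2.0 h |

| run | time / min | target / % | substrate / % |
|---|---|---|---|
| Wednesday's | 10.0 | 14.0 | 85.6 |
| Wednesday's | 20.0 | 26.6 | 70.0 |
| Wednesday's | 30.0 | 35.8 | 56.4 |
| Wednesday's | 60.0 | 45.6 | 29.7 |
| Wednesday's | 120 | 36.7 | 7.5 |
| Saturday's | 10.0 | 11.4 | 87.7 |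
| Saturday's | 20.0 | 23.0 | 73.3 |
| Saturday's | 30.0 | 30.9 | 61.4 |
| Saturday's | 60.0 | 41.8 | 33.8 |
| Saturday's | 120 | 36.5 | 9.0 |

(readings scatter by 0.3 percentage points)

- target at 2.0 h, in percent of the substrate charged
- the change that raises the amount of target at 2.0 h, in percent of the substrate charged most ("none" if none brings more than 2 percentage points) (eta / theta / none)
- amount of target at 2.0 h, in percent of the substrate charged, after eta

- eta: doubling the transfer coefficient of the gas phase, all else as stated
- theta: doubling the saturation concentration of gas phase, all else as stated

- what was read earlier has a scatter of 0.3 percentage points, one standard deviation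
- at the start none of the gas phase is in solution

So book substrate lost as target made, and ask how fast target goes late in a run. From 60.0 min to 120 min, Wednesday's run makes 22 points by that booking, yet target falls 8.9 points. The sum of the two, divided by the interval and the mean target present, gives 0.0126 min⁻¹; Saturday's run gives 0.0128 min⁻¹. Their mean, 0.0127 min⁻¹, is the target loss constant: the fraction of target present lost per minute, a pseudo-first-order constant. Substrate falls over the same stretch with a mean constant of 0.0225 min⁻¹.

Where does the flask stand at 2.0 h? My first answer, interpolating both runs linearly in charge, is 36.6 % of target and 8.10 % of substrate. Put those back: by this estimate the flask then makes target at 0.391 of the rate at which it loses it, so it is past its peak. Eta doubles the transfer coefficient of the gas phase and theta doubles its saturation concentration, and I expect either, if it brings the run forward, to lower target. My choice is none.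

The forecast gives 36.6 %, none and 35.4 %, holding that “By 2 h the target is past its peak, so faster conversion doesn't help”.

The flask gives 36.1 %. Eta moves target by −2.5 points and theta by −24 points, so the choice is none, and eta leaves 33.6 %.

    gas phase ⇌ dissolved gas, rate k1*(csat - [dissolved gas]) (kL = 0.00680 s⁻¹)
    substrate + dissolved gas → target (k = 0.0220 L mol⁻¹ s⁻¹)
    dissolved gas + target → over-reacted product (k = 0.0120 L mol⁻¹ s⁻¹)
    substrate + target → side product (k = 5.10 × 10⁻⁴ L mol⁻¹ s⁻¹)

Go on from this flask at 2.0 h, with 36.1 % of target and 8.3 % of substrate. Over the further 3.00 h, your loss constant takes that target down to 3.67 %, and the remaining substrate adds 1.61 %. The scheme's step to over-reacted product runs with c(dissolved gas), which reads 0.0165 M in this flask at 2.00 h and 0.0178 M in the neighbouring flask at 5.00 h. That neighbouring flask, left until 5.0 h, holds 5.31 % of target.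

The runs come from a simulation for an exercise; noise was put on by code.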